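**Numbering used throughout** (full names and SMILES are in the compound list after the steps): 1 4'-(benzyloxy)acetophenone; 2 its enol triflate; 3 the 1-arylvinyl pinacol boronate; 4 3-hydroxy-5-methylbenzaldehyde; 5 its benzyl ether; 6 the 2-bromo aldehyde; 7 the 2-(1-arylvinyl)benzaldehyde; 8 the (R)-indanone, substrate of the key step; 9 the (R)-chromanone, product of the key step; 10 the 6-bromo lactone; 11 the 6-boronate; 12 malonyl dichloride; 13 an acid chloride that is not isolated; 14 6-chloro-4-hydroxy-2-pyranone; 15 6-chloro-4-methoxy-2-pyranone; 16 the dibenzyl ether of the target; 17 the target.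

## Analysis of the target

The target 17 is a 3,4-dihydrocoumarin (chroman-2-one: O1, C2 carbonyl, C3 methylene, C4 methine) fused to a benzene ring (ring A, C4a to C8a) that is substituted at every position but C8: lactone oxygen at C8a, hydroxyl at C7, a 4-methoxy-2-oxo-2H-pyran-6-yl ring at C6, methyl at C5 and the C4 methine at C4a. C4 carries a 4-hydroxyphenyl ring (ring B) and is the only stereocenter (R); it is a diarylmethine, so there is no neighbouring stereocenter to relay from, and whatever sets it must tell apart two aryl groups of similar size. The sensitive groups are the aryl lactone, which hydroxide or alkoxide opens, the 4-methoxy-2-pyranone, a vinylogous carbonate that nucleophiles attack, hydrogenation catalysts reduce and strong Lewis acids can demethylate, and two oxidisable phenols. The hard part is ring A: three contiguous carbon substituents (C4a, C5, C6) beside a 1,3-dioxygen pattern (C7, C8a), with the C6–C6' bond wedged between the C5 methyl group and the C7 oxygen. A further constraint is that the phenol protecting groups must come off without touching the methyl enol ether of the pyranone. The strategy rests on the position of O1: it lies between the ring carbon C8a and the carbonyl C2, so the lactone is the aryl ester that oxygen insertion into the C1–C7a bond of a 3-arylindan-1-one would give, and that indanone needs only the one ring oxygen that becomes C7–OH. Once O1 is in place, C6 is para to it and ortho to the C7 oxygen, so the same feature also tells where the handle for the pyranone can be placed after the ring expansion.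

## Retrosynthetic reasoning

17 ⇒ 16 (the O–CH2Ph bonds at the C7 oxygen and at the ring B oxygen). The two phenols are unmasked last. Benzyl ethers pass through a peracid, palladium couplings and carbonate or phosphate bases, and a boron Lewis acid cuts them at low temperature. Neither hydrogenation, which would endanger the pyranone double bonds, nor base, which would open the lactone, is then needed. The forward step has to spare the methyl enol ether.

16 ⇒ 11 + 15 (C6–C6'). This bond joins two sp2 carbons and is the natural seam between ring A and the heterocycle. Cutting it late exposes the nucleophile-sensitive pyranone to only one further step and lets it enter as the finished unit 15 instead of being built on a crowded ring carbon. Boron goes on the arene and chlorine on the pyranone because C6 of 15 behaves as a vinylogous acid chloride and is the easy partner for oxidative addition. The forward coupling has to work at a doubly ortho-substituted boronate without opening the aryl lactone.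

15 ⇒ 14 ⇒ 13 ⇒ 12. The O–CH3 bond is cut to 14. Two molecules of 12 supply all ring carbons of 14 through the acid chloride 13, whose extra carbon is removed by hydrolysis and decarboxylation.

11 ⇒ 10 ⇒ 9 (C6–B, then C6–Br). The halogen is placed on the lactone and not earlier. In every intermediate before the ring expansion (5 to 8) the two positions ortho to the ring A ether oxygen stand in the same relation to the deactivating carbonyl-bearing carbon, one ortho and one para, so an electrophile has no dependable preference for the future C6. A second bromine at the aldehyde stage would also force the coupling that gives 7 to choose between two C–Br bonds. In 9 the case is different: C6 is para to the new lactone oxygen, ortho to the ether oxygen and ortho to the methyl group, C8 lies between two oxygens, and ring B has only one activating oxygen. The forward bromination needs this site selectivity, and the borylation needs a catalyst that accepts a doubly ortho-substituted bromide.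

9 ⇒ 8 (O1–C8a). Removing O1 contracts the lactone to the five-membered ketone 8. This is the disconnection around which the route is built. It takes one of the two ring A oxygens out of all earlier intermediates, so ring A can come from a simple 1,3,5-trisubstituted benzene, and it postpones the base-labile aryl ester to the second half of the synthesis. The forward reaction must move the aryl carbon, not the methylene carbon, to oxygen and must leave C4 alone.

8 ⇒ 7 (C1–C2 of the indanone, with hydrogen delivered to C3). The aldehyde C–H bond of 7 is added across its 1,1-diarylethene. The carbonyl carbon then stands exactly where the formyl carbon stood, so the later position of O1 is fixed by the substitution pattern of 4. A Friedel–Crafts closure would instead have to choose between ring A and ring B at positions that are both meta to an ether oxygen. The same step creates C3, the future C4, and a chiral bisphosphine–rhodium catalyst has to choose the alkene face.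

7 ⇒ 6 + 3 (aryl–vinyl bond). A cross-coupling at the only C–Br bond of 6, which the ortho formyl group activates, joins the two halves; 3 brings ring B already benzylated.

6 ⇒ 5 ⇒ 4 (C–Br, then O–benzyl). Bromine is wanted on the carbon between formyl and methyl, which is the carbon para to the ether oxygen of 5, the position an aryl ether directs to most strongly. Compound 4 supplies formyl, oxygen and methyl in a mutual meta relationship that electrophilic substitution cannot create.

3 ⇒ 2 ⇒ 1 (C–B, then the enol C–O bond). The 1-arylvinyl boronate comes from the methyl ketone 1 through its enol triflate 2; the ketone has a single enolisable position.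

## Alternatives that were turned down

Alternative 1: Ring A is taken apart at C4a–C5 and C6–C7 and rebuilt by a [4+2] benzannulation. A 1,3-dioxygenated silyl diene that already carries C4, obtained from a desymmetrised 3-arylglutaric derivative, adds to an alkynoate dienophile; elimination and acid work-up aromatise the adduct. The product of this step is the resorcylate A1, allyl (R)-2,4-dihydroxy-5-[3-methoxy-3-oxo-1-[4-(triisopropylsilyloxy)phenyl]propyl]-6-methylbenzoate.
- For: in A1 both ring oxygens and the methyl group arrive at defined carbons through the polarity match of the two partners, there is no migration question and no late halogenation, and the stereocenter comes from a classical desymmetrisation. On regiochemical certainty and on the origin of the stereocenter this plan is stronger than the chosen one.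
- Against: A1 carries an ester, not a pyranone, at C6, so the heterocycle would have to be built through several more C–C and C–O bond formations on a carbon flanked by methyl and hydroxyl. The diene is a base-sensitive bis(silyl enol ether) with a second ester in its chain. Its cycloaddition with an internal, weakly activated alkynoate to a hexasubstituted benzene is the sterically worst case for this annulation. Differentiating the two phenols of A1 and closing the lactone add further steps.
- In its place the chosen route offers the complete methoxypyranone in one coupling and a longest linear sequence of nine steps.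

Alternative 2: C2–C3 and O1–C2 are cut together with C4–H. A 1,1-diarylethene whose ring A already holds both oxygens, the methyl group and the pyranone is carbonylated: a chiral palladium hydride delivers hydrogen to C4, the one-carbon unit inserts at C3, and the C8a hydroxyl captures the acyl palladium. The product of this step is A2, (R)-6-[7-hydroxy-5-methyl-2-oxo-4-[4-(triisopropylsilyloxy)phenyl]chroman-6-yl]-4-methoxy-2H-pyran-2-one. A2 is a single silyl ether cleavage away from 17.
- For: in A2 the lactone ring, the carbonyl carbon and the stereocenter appear in a single late step, and ring A needs no oxygen insertion because it starts as a resorcinol-type ring. On convergence and step count this plan is stronger than the chosen one.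
- Against: the stereo-determining event on the way to A2 is hydride delivery to an alkene whose two substituents are both aryl rings, one of them doubly ortho-substituted and twisted out of conjugation. The catalyst has no anchoring point comparable to an acyl–metal bond. The alkene carbon sits between an ortho hydroxyl and an ortho methyl group. The pyranone has to survive palladium hydride and acid promoters. Enantioselective hydrocarbonylation of this alkene class would have to be developed.
- Compared with the route to A2, the chosen route separates the tasks. The stereocenter is set by an intramolecular hydroacylation that runs through a six-membered acyl rhodacycle, a known reaction class, and the oxygen is introduced by a classical rearrangement.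

Alternative 3: The pyranone is cut at its ring oxygen–C6' bond and formed on the arene. An aryl alkynyl ketone with a tert-butyl ester terminus undergoes 6-endo-dig attack of the ester carbonyl oxygen on the gold-activated alkyne with loss of the tert-butyl group. The product of this step is the hydroxypyranone A3, methyl (R)-3-[2,4-bis(benzyloxy)-5-(4-hydroxy-2-oxo-2H-pyran-6-yl)-6-methylphenyl]-3-[4-(benzyloxy)phenyl]propanoate.
- For: the crowded C6–C6' bond of A3 is made with a slim alkyne and not by a hindered aryl–heteroaryl coupling, and the gold step is neutral. On this point the plan is stronger than the chosen one, whose coupling in step 12 joins a doubly ortho-substituted boronate.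
- Against: A3 is still four operations from the target (O-methylation of a 4-hydroxypyranone with its O2/O4 ambiguity, removal of three benzyl ethers, lactonisation). The ynone precursor is a Michael acceptor open to 5-exo closure and hydration. The alkyne must still be placed between methyl and benzyloxy on a hexasubstituted ring. The key step does nothing for C4, so a separate asymmetric step is needed.
- The chosen route installs the finished methoxypyranone in one step and includes the creation of the stereocenter; a tin-based variant is available if the boron coupling is slow.

Key step: step 7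

Assumption: (R)-BINAP is written for the hydroacylation catalyst; if hydride delivery on this substrate favours the other alkene face, (S)-BINAP is used instead with no other change.

## Route

Step 1
Reactants: 1 4'-(benzyloxy)acetophenone
Product: 2 1-[4-(benzyloxy)phenyl]vinyl trifluoromethanesulfonate
Conditions: KN(SiMe3)2, THF, −78 °C; then PhNTf2, −78 → 0 °C
Reagents that add atoms: N-phenylbis(trifluoromethanesulfonimide), O=S(=O)(N(c1ccccc1)S(=O)(=O)C(F)(F)F)C(F)(F)F
Why: Enol triflate formation: the methyl ketone has one enolisable position, and the potassium enolate is sulfonylated on oxygen by the triflimide.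

Step 2
Reactants: 2 1-[4-(benzyloxy)phenyl]vinyl trifluoromethanesulfonate
Product: 3 2-{1-[4-(benzyloxy)phenyl]vinyl}-4,4,5,5-tetramethyl-1,3,2-dioxaborolane
Conditions: B2pin2, PdCl2(PPh3)2, PPh3, KOPh, toluene, 50 °C
Reagents that add atoms: bis(pinacolato)diboron, CC1(C)OB(OC1(C)C)B1OC(C)(C)C(C)(C)O1
Why: Miyaura borylation of an alkenyl triflate: oxidative addition of the C–O bond to zerovalent palladium, transmetalation with the phenoxide-activated diboron and reductive elimination; the weak base keeps the product from coupling with unreacted triflate.

Step 3
Reactants: 4 3-hydroxy-5-methylbenzaldehyde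
Product: 5 3-(benzyloxy)-5-methylbenzaldehyde
Conditions: BnBr, K2CO3, DMF, 25 °C
Reagents that add atoms: benzyl bromide, BrCc1ccccc1
Why: Williamson ether synthesis on the phenoxide; the aldehyde is inert to carbonate. Protecting before halogenation makes the ether oxygen the only strong director in the next step.

Step 4
Reactants: 5 3-(benzyloxy)-5-methylbenzaldehyde
Product: 6 5-(benzyloxy)-2-bromo-3-methylbenzaldehyde
Conditions: NBS, DMF, 25 °C, dark
Reagents that add atoms: N-bromosuccinimide, O=C1CCC(=O)N1Br
Why: Electrophilic aromatic bromination para to the ether oxygen, the site that both parent patterns (a 3-alkoxybenzaldehyde and a 3-methyl aryl ether) select; this carbon lies between formyl and methyl. The polar solvent and exclusion of light suppress radical bromination of the benzylic positions.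

Step 5
Reactants: 6 5-(benzyloxy)-2-bromo-3-methylbenzaldehyde, 3 2-{1-[4-(benzyloxy)phenyl]vinyl}-4,4,5,5-tetramethyl-1,3,2-dioxaborolane
Product: 7 5-(benzyloxy)-2-{1-[4-(benzyloxy)phenyl]vinyl}-3-methylbenzaldehyde
Conditions: Pd(OAc)2, SPhos, K3PO4, toluene/H2O, 80 °C
Reagents that add atoms: none
Why: Suzuki–Miyaura coupling at the only C–Br bond, which the ortho formyl group activates toward oxidative addition; the bulky biaryl phosphine is chosen for the doubly ortho-substituted bromide, and the aldehyde tolerates phosphate.

Step 6
Reactants: 7 5-(benzyloxy)-2-{1-[4-(benzyloxy)phenyl]vinyl}-3-methylbenzaldehyde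
Product: 8 (R)-6-(benzyloxy)-3-[4-(benzyloxy)phenyl]-4-methylindan-1-one
Conditions: [Rh((R)-BINAP)]BF4 (5 mol %), CH2Cl2, 25 °C
Reagents that add atoms: none
Why: Enantioselective intramolecular alkene hydroacylation, a reaction known for 2-(1-substituted vinyl)benzaldehydes: the aldehyde C–H bond adds to monovalent rhodium, the hydride inserts at the internal alkene carbon, and C–C reductive elimination from the six-membered acyl rhodacycle forms C1–C2. The C3 stereocenter is set in the hydride transfer, where the chiral bisphosphine on the substrate-bound metal selects the alkene face.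

Step 7
Reactants: 8 (R)-6-(benzyloxy)-3-[4-(benzyloxy)phenyl]-4-methylindan-1-one
Product: 9 (R)-7-(benzyloxy)-4-[4-(benzyloxy)phenyl]-5-methylchroman-2-one
Conditions: mCPBA, CF3CO2H, CH2Cl2, 0 → 25 °C, dark
Reagents that add atoms: 3-chloroperbenzoic acid, O=C(OO)c1cccc(Cl)c1
Why: Baeyer–Villiger oxidation of an aryl alkyl ketone; the closest known case is the peracid conversion of 1-indanones into 3,4-dihydrocoumarins. The acid-activated carbonyl of 8 adds the peracid to give the tetrahedral peroxy adduct, and in the slow step C7a (the future C8a) shifts from carbon to the proximal peroxide oxygen as 3-chlorobenzoate leaves, which forms O1–C8a. The six-membered lactone ring therefore arises by ring expansion through a 1,2-aryl shift and not by an end-to-end closure; both ring bonds of the five-membered adduct can align antiperiplanar to the O–O bond, so the choice between them is electronic. The step needs regioselectivity between the aryl carbon and the C2 methylene: the aryl carbon can bridge the developing positive charge, it has an ortho alkyl substituent and, because the bromide is not yet present, no acceptor in its para position, whereas the competitor is a primary carbon. No stereocenter is created; C3 of 8 (C4 of 9) is not enolisable and is not part of the migrating bond, so it keeps its R configuration. Chemoselectivity over the two benzyloxy-substituted rings is secured by the use of a carboxylic acid rather than a sulfonic acid as promoter, the low temperature and the exclusion of light.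

Step 8
Reactants: 9 (R)-7-(benzyloxy)-4-[4-(benzyloxy)phenyl]-5-methylchroman-2-one
Product: 10 (R)-7-(benzyloxy)-4-[4-(benzyloxy)phenyl]-6-bromo-5-methylchroman-2-one
Conditions: NBS, MeCN, 0 → 25 °C, dark
Reagents that add atoms: N-bromosuccinimide, O=C1CCC(=O)N1Br
Why: Electrophilic aromatic bromination: C6 is ortho to the benzyloxy group, ortho to methyl and para to the lactone oxygen, C8 lies between two oxygens (the least reactive position of a 1,3-dioxygenated ring), and ring B is activated by one ether oxygen only. Diethers of 5-methylresorcinol are known to brominate beside the methyl group.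

Step 9
Reactants: 10 (R)-7-(benzyloxy)-4-[4-(benzyloxy)phenyl]-6-bromo-5-methylchroman-2-one
Product: 11 (R)-7-(benzyloxy)-4-[4-(benzyloxy)phenyl]-5-methyl-6-(4,4,5,5-tetramethyl-1,3,2-dioxaborolan-2-yl)chroman-2-one
Conditions: B2pin2, Pd(OAc)2, SPhos, KOAc, 1,4-dioxane, 90 °C
Reagents that add atoms: bis(pinacolato)diboron, CC1(C)OB(OC1(C)C)B1OC(C)(C)C(C)(C)O1
Why: Miyaura borylation; the biaryl phosphine lets zerovalent palladium insert into the doubly ortho-substituted C–Br bond, and anhydrous acetate is too weak a base to open the aryl lactone.

Step 10
Reactants: 12 malonyl dichloride (2 equiv)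
Product: 14 6-chloro-4-hydroxy-2H-pyran-2-one, via 6-chloro-4-hydroxy-2-oxo-2H-pyran-3-carbonyl chloride 13 (not isolated)
Conditions: neat, 25 °C, 3 d; then H2O, 1,4-dioxane, 25 → 60 °C
Reagents that add atoms: none
Why: Self-condensation of the bis(acid chloride): C-acylation of one molecule by a second, then closure of an enol oxygen onto an acid chloride, gives the pyranone carbonyl chloride 13. Water hydrolyses the remaining acid chloride and the vinylogous β-keto acid decarboxylates; this is the known access to 14.

Step 11
Reactants: 14 6-chloro-4-hydroxy-2H-pyran-2-one
Product: 15 6-chloro-4-methoxy-2H-pyran-2-one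
Conditions: Me2SO4, K2CO3, acetone, 25 °C
Reagents that add atoms: dimethyl sulfate, COS(=O)(=O)OC
Why: O-Alkylation of the vinylogous acid with dimethyl sulfate and carbonate, the standard route from 4-hydroxy-2-pyranones to 4-methoxy-2-pyranones; the delocalised anion is a poor nucleophile toward the C6 chloride of a second molecule.

Step 12
Reactants: 11 (R)-7-(benzyloxy)-4-[4-(benzyloxy)phenyl]-5-methyl-6-(4,4,5,5-tetramethyl-1,3,2-dioxaborolan-2-yl)chroman-2-one, 15 6-chloro-4-methoxy-2H-pyran-2-one
Product: 16 (R)-7-(benzyloxy)-4-[4-(benzyloxy)phenyl]-6-(4-methoxy-2-oxo-2H-pyran-6-yl)-5-methylchroman-2-one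
Conditions: Pd2(dba)3, SPhos, CsF, 1,4-dioxane, 90 °C
Reagents that add atoms: none
Why: Suzuki–Miyaura coupling of a halo-2-pyranone: the C6–Cl bond of 15 is a vinylogous acid chloride and adds readily to zerovalent palladium, and the biaryl phosphine speeds transmetalation of the hindered boronate. Anhydrous fluoride activates the pinacol boronate without the hydroxide that would open the aryl lactone or hydrolyse 15.

Step 13
Reactants: 16 (R)-7-(benzyloxy)-4-[4-(benzyloxy)phenyl]-6-(4-methoxy-2-oxo-2H-pyran-6-yl)-5-methylchroman-2-one
Product: 17 (R)-7-hydroxy-4-(4-hydroxyphenyl)-6-(4-methoxy-2-oxo-2H-pyran-6-yl)-5-methylchroman-2-one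
Conditions: BCl3, pentamethylbenzene, CH2Cl2, −78 °C; then MeOH
Reagents that add atoms: none
Why: Lewis-acid cleavage of aryl benzyl ethers at low temperature; pentamethylbenzene traps the benzyl cation without complexing the boron halide, which prevents C-benzylation of the phenol rings. At −78 °C the methyl enol ether of the pyranone and the lactone should not be attacked, and no stereocenter is touched.

## Compound list

1 | 4'-(benzyloxy)acetophenone | CC(=O)c1ccc(OCc2ccccc2)cc1 | starting material
2 | 1-[4-(benzyloxy)phenyl]vinyl trifluoromethanesulfonate | C=C(OS(=O)(=O)C(F)(F)F)c1ccc(OCc2ccccc2)cc1 | intermediate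
3 | 2-{1-[4-(benzyloxy)phenyl]vinyl}-4,4,5,5-tetramethyl-1,3,2-dioxaborolane | C=C(B1OC(C)(C)C(C)(C)O1)c1ccc(OCc2ccccc2)cc1 | intermediate
4 | 3-hydroxy-5-methylbenzaldehyde | Cc1cc(O)cc(C=O)c1 | starting material
5 | 3-(benzyloxy)-5-methylbenzaldehyde | Cc1cc(OCc2ccccc2)cc(C=O)c1 | intermediate
6 | 5-(benzyloxy)-2-bromo-3-methylbenzaldehyde | Cc1cc(OCc2ccccc2)cc(C=O)c1Br | intermediate
7 | 5-(benzyloxy)-2-{1-[4-(benzyloxy)phenyl]vinyl}-3-methylbenzaldehyde | Cc1cc(OCc2ccccc2)cc(C=O)c1C(=C)c1ccc(OCc2ccccc2)cc1 | intermediate
8 | (R)-6-(benzyloxy)-3-[4-(benzyloxy)phenyl]-4-methylindan-1-one | Cc1cc(OCc2ccccc2)cc2c1[C@@H](c1ccc(OCc3ccccc3)cc1)CC2=O | intermediate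
9 | (R)-7-(benzyloxy)-4-[4-(benzyloxy)phenyl]-5-methylchroman-2-one | Cc1cc(OCc2ccccc2)cc2c1[C@@H](c1ccc(OCc3ccccc3)cc1)CC(=O)O2 | intermediate
10 | (R)-7-(benzyloxy)-4-[4-(benzyloxy)phenyl]-6-bromo-5-methylchroman-2-one | Cc1c(Br)c(OCc2ccccc2)cc2c1[C@@H](c1ccc(OCc3ccccc3)cc1)CC(=O)O2 | intermediate
11 | (R)-7-(benzyloxy)-4-[4-(benzyloxy)phenyl]-5-methyl-6-(4,4,5,5-tetramethyl-1,3,2-dioxaborolan-2-yl)chroman-2-one | Cc1c(B3OC(C)(C)C(C)(C)O3)c(OCc2ccccc2)cc2c1[C@@H](c1ccc(OCc3ccccc3)cc1)CC(=O)O2 | intermediate
12 | malonyl dichloride | O=C(Cl)CC(=O)Cl | starting material
13 | 6-chloro-4-hydroxy-2-oxo-2H-pyran-3-carbonyl chloride | O=C(Cl)c1c(O)cc(Cl)oc1=O | intermediate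
14 | 6-chloro-4-hydroxy-2H-pyran-2-one | O=c1cc(O)cc(Cl)o1 | intermediate
15 | 6-chloro-4-methoxy-2H-pyran-2-one | COc1cc(Cl)oc(=O)c1 | intermediate
16 | (R)-7-(benzyloxy)-4-[4-(benzyloxy)phenyl]-6-(4-methoxy-2-oxo-2H-pyran-6-yl)-5-methylchroman-2-one | COc1cc(-c2c(OCc3ccccc3)cc3c(c2C)[C@@H](c2ccc(OCc4ccccc4)cc2)CC(=O)O3)oc(=O)c1 | intermediate
17 | (R)-7-hydroxy-4-(4-hydroxyphenyl)-6-(4-methoxy-2-oxo-2H-pyran-6-yl)-5-methylchroman-2-one | COc1cc(-c2c(O)cc3c(c2C)[C@@H](c2ccc(O)cc2)CC(=O)O3)oc(=O)c1 | target

## Step count and least certain steps

Total: 13 steps. Longest linear sequence: 9 steps (4 → 5 → 6 → 7 → 8 → 9 → 10 → 11 → 16 → 17; the branch from 1 is equally long, the branch from 12 is four steps).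

Step 7 (key step). The most likely failures are incomplete oxygen insertion, because a conjugated aryl ketone is a slow acceptor for the peracid; migration of the methylene carbon in place of the aryl carbon; and ring hydroxylation of the benzyloxy-substituted rings if the acid is made stronger to force conversion. The fallback sets out from 8 and returns at 9 and replaces the ketone–peracid adduct by a benzylic hydroperoxide, in which an aryl group is the only competent carbon migrant. NaBH4 in MeOH reduces 8 to (3R)-6-(benzyloxy)-3-[4-(benzyloxy)phenyl]-4-methylindan-1-ol F1 (both C1 epimers). Concentrated aqueous H2O2 with catalytic H2SO4 at 0 °C converts it into (3R)-6-(benzyloxy)-3-[4-(benzyloxy)phenyl]-1-hydroperoxy-4-methylindane F2. BF3·OEt2 in CH2Cl2 at low temperature induces the Hock rearrangement (loss of water with aryl shift to oxygen, then capture of the cyclic oxocarbenium ion by water) to (4R)-7-(benzyloxy)-4-[4-(benzyloxy)phenyl]-5-methylchroman-2-ol F3. Oxidation of this lactol with TEMPO and PhI(OAc)2 gives 9.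

Step 6. The most likely failures are stalling of the cyclisation with decarbonylation of the acyl rhodium hydride, because the 1,1-diarylethene is twisted and flanked by the C3 methyl group, and poor facial selectivity, because both alkene substituents are aryl rings. The fallback sets out from 6 and returns at 8 and forms the C3–C3a bond instead of the C1–C2 bond. MeMgBr adds to 6 to give 1-[5-(benzyloxy)-2-bromo-3-methylphenyl]ethan-1-ol F4. Dess–Martin periodinane oxidises it to 1-[5-(benzyloxy)-2-bromo-3-methylphenyl]ethan-1-one F5. Claisen–Schmidt condensation with commercial 4-(benzyloxy)benzaldehyde (NaOH, EtOH) gives (E)-1-[5-(benzyloxy)-2-bromo-3-methylphenyl]-3-[4-(benzyloxy)phenyl]prop-2-en-1-one F6. An enantioselective intramolecular reductive Heck cyclisation (Pd(OAc)2, a chiral biaryl bisphosphine of the MeO-BIPHEP type, HCO2Na, DMF, 80 °C) adds the aryl palladium to the β-carbon, and the palladium enolate is reduced, which gives 8.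

Step 8. The most likely failures are poor site selectivity (attack at C8 or on ring B ortho to its ether oxygen) and radical substitution at the doubly benzylic C4–H if light is not excluded. The fallback sets out from 9 and returns at 10 and lets a free phenol direct the halogen. NaOMe in MeOH at 0 °C opens the lactone to methyl (3R)-3-[4-(benzyloxy)-2-hydroxy-6-methylphenyl]-3-[4-(benzyloxy)phenyl]propanoate F7, in which the future C6 is para to the freed hydroxyl. NBS in CH2Cl2 at −20 °C gives methyl (3R)-3-[4-(benzyloxy)-3-bromo-6-hydroxy-2-methylphenyl]-3-[4-(benzyloxy)phenyl]propanoate F8. TsOH in toluene at 80 °C closes the lactone again with loss of methanol and gives 10.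

Step 12. The most likely failures are slow transmetalation of the doubly ortho-substituted boronate with protodeboronation, and opening of the aryl lactone or hydrolysis of the chloropyranone if more basic or wetter conditions are needed. The borylation of step 9 at the same crowded carbon can also stall at protodebromination. The fallback sets out from 10, bypasses 11 and returns at 16, with a neutral tin coupling in place of the base-mediated boron coupling. Me3SnSnMe3 and Pd(PPh3)4 in toluene at 100 °C give (R)-7-(benzyloxy)-4-[4-(benzyloxy)phenyl]-5-methyl-6-(trimethylstannyl)chroman-2-one F9. A Stille coupling with 15 (Pd2(dba)3, AsPh3, CuI, DMF, 60 °C) gives 16.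

Step 10. The most likely failures are oligomerisation during the neat self-condensation and loss of the C6 chloride during the aqueous decarboxylation. The fallback sets out from 12 and returns at 14 and isolates a stable derivative of 13 before hydrolysis. Compound 12 with acetone in Et2O at 25 °C gives the crystalline adduct 7-chloro-2,2-dimethylpyrano[4,3-d][1,3]dioxine-4,5-dione F10. After purification, water in 1,4-dioxane at 80 °C releases acetone and carbon dioxide and gives 14.

Step 13. The most likely failures are loss of the pyranone methyl group to the boron halide and C-benzylation of the phenol rings if the cation is not trapped fast enough. The fallback sets out from 16 and returns at 17 and uses hydrogenolysis instead of Lewis acid cleavage: Pd(OH)2/C with H2 (1 atm) in EtOAc at 25 °C, stopped as soon as 16 is consumed so that the pyranone double bonds are not reduced. It makes no new compound.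

## Further compounds

F1 | step 7 | (3R)-6-(benzyloxy)-3-[4-(benzyloxy)phenyl]-4-methylindan-1-ol (C1 epimers) | Cc1cc(OCc2ccccc2)cc2c1[C@@H](c1ccc(OCc3ccccc3)cc1)CC2O
F2 | step 7 | (3R)-6-(benzyloxy)-3-[4-(benzyloxy)phenyl]-1-hydroperoxy-4-methylindane (C1 epimers) | Cc1cc(OCc2ccccc2)cc2c1[C@@H](c1ccc(OCc3ccccc3)cc1)CC2OO
F3 | step 7 | (4R)-7-(benzyloxy)-4-[4-(benzyloxy)phenyl]-5-methylchroman-2-ol (C2 epimers) | Cc1cc(OCc2ccccc2)cc2c1[C@@H](c1ccc(OCc3ccccc3)cc1)CC(O)O2
F4 | step 6 | 1-[5-(benzyloxy)-2-bromo-3-methylphenyl]ethan-1-ol (racemic) | Cc1cc(OCc2ccccc2)cc(C(C)O)c1Br
F5 | step 6 | 1-[5-(benzyloxy)-2-bromo-3-methylphenyl]ethan-1-one | Cc1cc(OCc2ccccc2)cc(C(C)=O)c1Br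
F6 | step 6 | (E)-1-[5-(benzyloxy)-2-bromo-3-methylphenyl]-3-[4-(benzyloxy)phenyl]prop-2-en-1-one | Cc1cc(OCc2ccccc2)cc(C(=O)/C=C/c2ccc(OCc3ccccc3)cc2)c1Br
F7 | step 8 | methyl (3R)-3-[4-(benzyloxy)-2-hydroxy-6-methylphenyl]-3-[4-(benzyloxy)phenyl]propanoate | Cc1cc(OCc2ccccc2)cc(O)c1[C@@H](c1ccc(OCc3ccccc3)cc1)CC(=O)OC
F8 | step 8 | methyl (3R)-3-[4-(benzyloxy)-3-bromo-6-hydroxy-2-methylphenyl]-3-[4-(benzyloxy)phenyl]propanoate | Cc1c(Br)c(OCc2ccccc2)cc(O)c1[C@@H](c1ccc(OCc3ccccc3)cc1)CC(=O)OC
F9 | step 12 | (R)-7-(benzyloxy)-4-[4-(benzyloxy)phenyl]-5-methyl-6-(trimethylstannyl)chroman-2-one | Cc1c([Sn](C)(C)C)c(OCc2ccccc2)cc2c1[C@@H](c1ccc(OCc3ccccc3)cc1)CC(=O)O2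
F10 | step 10 | 7-chloro-2,2-dimethylpyrano[4,3-d][1,3]dioxine-4,5-dione | CC1(C)OC(=O)c2c(O1)cc(Cl)oc2=O
F0 | step 13 | none | none
A1 | alternative 1 | allyl (R)-2,4-dihydroxy-5-[3-methoxy-3-oxo-1-[4-(triisopropylsilyloxy)phenyl]propyl]-6-methylbenzoate | C=CCOC(=O)c1c(O)cc(O)c(c1C)[C@@H](c1ccc(O[Si](C(C)C)(C(C)C)C(C)C)cc1)CC(=O)OC
A2 | alternative 2 | (R)-6-[7-hydroxy-5-methyl-2-oxo-4-[4-(triisopropylsilyloxy)phenyl]chroman-6-yl]-4-methoxy-2H-pyran-2-one | COc1cc(-c2c(O)cc3c(c2C)[C@@H](c2ccc(O[Si](C(C)C)(C(C)C)C(C)C)cc2)CC(=O)O3)oc(=O)c1
A3 | alternative 3 | methyl (R)-3-[2,4-bis(benzyloxy)-5-(4-hydroxy-2-oxo-2H-pyran-6-yl)-6-methylphenyl]-3-[4-(benzyloxy)phenyl]propanoate | O=c1cc(O)cc(-c2c(OCc3ccccc3)cc(OCc3ccccc3)c(c2C)[C@@H](c2ccc(OCc3ccccc3)cc2)CC(=O)OC)o1
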